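**Retrosynthetic overview**

1. Ageconyflavone C (11) ⇐ its 4'-O-benzyl ether 10 by hydrogenolysis in the last step; rings A and B are bought as phenols, and ring C is the only ring that is made.
2. 10 ⇐ one-pot four-component assembly of ring C from aryl iodide 3, propiolic acid 6, CO 7 and iodophenol 5: C1'–C2 (Sonogashira), C3–C4 and C4–C4a (decarboxylative carbonylative alkynylation), O1–C2 (6-endo-dig oxa-Michael).
3. Enabling feature: the 4-pyranone ring (O1, C2, C3, C4, C4a, C8a) is the cycloisomer of an ortho-hydroxyaryl aryl ynone. C2=C3 sits at the alkyne oxidation level, C4 is a carbonyl carbon that CO can supply, O1 stands ortho to C4a on ring A, and C2 carries ring B through a bond that maps onto an aryl–alkyne bond.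
4. 3 ⇐ 2,6-dimethoxyphenol 1 (para-iodination, O-benzylation); 5 ⇐ 3,4,5-trimethoxyphenol 4 (ortho-iodination).

Key step: step 4

Remark: the target has no stereocentre, stereogenic axis or stereogenic double bond, so the achiral structure is the single compound asked for and no step has to set stereochemistry.

**Route**

Step 1
Reactants: 1 2,6-dimethoxyphenol (syringol)
Product: 2 4-iodo-2,6-dimethoxyphenol
Conditions: NIS (1.0 equiv), TFA (cat.), MeCN, 0 °C, dark
Reagents that add atoms: N-iodosuccinimide, O=C1CCC(=O)N1I
Why: Electrophilic aromatic iodination (SEAr) should go to C4, the position para to the free hydroxyl, which dominates the directing effects, while the low temperature and exactly one equivalent of NIS limit oxidation of the phenol.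

Step 2
Reactants: 2 4-iodo-2,6-dimethoxyphenol
Product: 3 2-(benzyloxy)-5-iodo-1,3-dimethoxybenzene
Conditions: BnBr, K2CO3, DMF, 60 °C
Reagents that add atoms: benzyl bromide, BrCc1ccccc1
Why: Williamson ether synthesis (SN2 of the phenoxide on benzyl bromide); the di-ortho-methoxy phenoxide is hindered but should still be alkylated in DMF, and the aryl iodide is inert to these conditions.

Step 3
Reactants: 4 3,4,5-trimethoxyphenol
Product: 5 2-iodo-3,4,5-trimethoxyphenol
Conditions: NIS (1.0 equiv), MeCN, −20 to 0 °C, dark
Reagents that add atoms: N-iodosuccinimide, O=C1CCC(=O)N1I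
Why: Electrophilic aromatic iodination (SEAr); C2 and C6 are the only free positions and are equivalent, each ortho to OH and ortho/para to OMe, so regiochemistry is not an issue and one equivalent of NIS at low temperature should stop at the mono-iodide because the first iodine hinders and deactivates the ring.

Step 4
Reactants: 3 2-(benzyloxy)-5-iodo-1,3-dimethoxybenzene; 6 propiolic acid; 5 2-iodo-3,4,5-trimethoxyphenol; 7 carbon monoxide
Product: 10 2-[4-(benzyloxy)-3,5-dimethoxyphenyl]-5,6,7-trimethoxy-4H-chromen-4-one (O-benzyl ageconyflavone C), via arylpropiolic acid 8 (not isolated), via ortho-hydroxyaryl ynone 9 (not isolated)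
Conditions: 3, 6 (1.1 equiv), PdCl2(PPh3)2 (5 mol %), dppb (10 mol %), DBU (4 equiv), DMSO, 35 °C; then 5 (1.1 equiv), CO (1 atm), 80 °C, same pot
Reagents that add atoms: none
Why: Pd(0) adds to the unhindered C–I bond of 3 and couples it with DBU propiolate in a copper-free Sonogashira reaction at 35 °C, which makes the C1'–C2 bond and leaves arylpropiolate 8; after 5 and CO are added, Pd(0) adds to the C–I bond of 5, CO inserts to give an aroyl–Pd species, the carboxylate of 8 exchanges onto Pd and loses CO2, and the resulting alkynyl(aroyl)Pd reductively eliminates ynone 9 (C3–C4 and C4–C4a bonds). DBU then delivers the ortho-phenoxide of 9 to the ynone β-carbon, and protonation at C3 gives the 4-pyranone ring (O1–C2 bond). The closest known reaction types are the one-pot Sonogashira/carbonylative alkynylation/annulation synthesis of flavones from an aryl halide, an acetylene surrogate, CO and a 2-iodophenol, and the one-pot non-carbonylative then decarboxylative carbonylative double coupling of propiolic acid with two aryl iodides to diaryl ynones. Ring C closes in the 6-endo-dig mode (oxa-Michael), and no stereocentre is formed. The step needs three selectivities: the order of the two aryl iodides is secured by staging (3 couples at 35 °C without CO before the slower, di-ortho-substituted 5 is added and the pot is heated under CO); carbonylative over direct alkynylation in the second stage is secured by the electron-rich, hindered aryl–Pd from 5, which should insert CO faster than it is alkynylated, and any 8 that protodecarboxylates to the terminal arylalkyne converges on the same ynone by carbonylative Sonogashira coupling; 6-endo over 5-exo (aurone) closure is favoured by the amine base in a polar solvent, which leads to the thermodynamic conjugate-addition product.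

Step 5
Reactants: 10 2-[4-(benzyloxy)-3,5-dimethoxyphenyl]-5,6,7-trimethoxy-4H-chromen-4-one
Product: 11 Ageconyflavone C, 2-(4-hydroxy-3,5-dimethoxyphenyl)-5,6,7-trimethoxy-4H-chromen-4-one
Conditions: H2 (1 atm), 10% Pd/C, EtOAc/MeOH, rt
Reagents that add atoms: none
Why: Palladium-catalysed hydrogenolysis of the benzyl aryl ether; the C2=C3 bond of the flavone is a doubly aryl-conjugated vinylogous ester and should survive 1 atm of hydrogen at room temperature if the reaction is stopped once debenzylation is complete, and no Lewis acid touches the labile 5-OMe group.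

**Compound list**

1 | 2,6-dimethoxyphenol (syringol) | COc1cccc(OC)c1O | starting material
2 | 4-iodo-2,6-dimethoxyphenol | COc1cc(I)cc(OC)c1O | intermediate
3 | 2-(benzyloxy)-5-iodo-1,3-dimethoxybenzene | COc1cc(I)cc(OC)c1OCc1ccccc1 | intermediate
4 | 3,4,5-trimethoxyphenol | COc1cc(O)cc(OC)c1OC | starting material
5 | 2-iodo-3,4,5-trimethoxyphenol | COc1cc(O)c(I)c(OC)c1OC | intermediate
6 | propiolic acid (prop-2-ynoic acid) | C#CC(=O)O | starting material
7 | carbon monoxide | [C-]#[O+] | starting material
8 | 3-[4-(benzyloxy)-3,5-dimethoxyphenyl]prop-2-ynoic acid, present in the flask as its DBU salt in step 4 | COc1cc(C#CC(=O)O)cc(OC)c1OCc1ccccc1 | intermediate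
9 | 3-[4-(benzyloxy)-3,5-dimethoxyphenyl]-1-(6-hydroxy-2,3,4-trimethoxyphenyl)prop-2-yn-1-one, formed in the flask in step 4 | COc1cc(C#CC(=O)c2c(O)cc(OC)c(OC)c2OC)cc(OC)c1OCc1ccccc1 | intermediate
10 | 2-[4-(benzyloxy)-3,5-dimethoxyphenyl]-5,6,7-trimethoxy-4H-chromen-4-one | COc1cc(-c2cc(=O)c3c(OC)c(OC)c(OC)cc3o2)cc(OC)c1OCc1ccccc1 | intermediate
11 | Ageconyflavone C, 2-(4-hydroxy-3,5-dimethoxyphenyl)-5,6,7-trimethoxy-4H-chromen-4-one | COc1cc(-c2cc(=O)c3c(OC)c(OC)c(OC)cc3o2)cc(OC)c1O | target

**Step count**

Total step count: 5 (steps 1, 2, 4, 5 in the main line; step 3 in the side branch).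
Longest linear sequence: 4 steps (1 → 2 → 3 → 10 → 11).

**Steps most likely to fail, with fallbacks**

Step 4 (key step). Oxidative addition of Pd(0) into the di-ortho-substituted, electron-rich C–I bond of 5 may be so slow that the arylpropiolate is lost to protodecarboxylation and alkyne homocoupling. The aroyl–Pd species may also be intercepted by phenoxide to give aryl esters, or ynone 9 may close in the 5-exo mode to the aurone. The fallback is the classical chalcone route; it sets out from 3 and 4 and comes back at 10. Iodine–lithium exchange on 3 (n-BuLi, THF, −78 °C) and a DMF quench should give 4-(benzyloxy)-3,5-dimethoxybenzaldehyde F1. Friedel–Crafts/Fries acetylation of 4 (Ac2O, BF3·OEt2, 70 °C) should give 1-(6-hydroxy-2,3,4-trimethoxyphenyl)ethanone F2. Claisen–Schmidt condensation of F1 with F2 (KOH, EtOH, rt) should give (E)-3-[4-(benzyloxy)-3,5-dimethoxyphenyl]-1-(6-hydroxy-2,3,4-trimethoxyphenyl)prop-2-en-1-one F3. Oxidative cyclisation of F3 with catalytic I2 in DMSO at 130 °C should then close ring C and give 10.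

Step 1. One-electron oxidation of the very electron-rich phenol by the iodinating agent (para–para oxidative dimerisation towards the diphenoquinone) may outrun C–I bond formation. The fallback sets out from 1 and comes back at 3, and brings iodine in only after the phenol is capped. Para-bromination of 1 with NBS (CH2Cl2, −40 °C), a halogenation that is established for this phenol, should give 4-bromo-2,6-dimethoxyphenol F4, which is also a catalogue compound. O-Benzylation (BnBr, K2CO3, DMF) should give 2-(benzyloxy)-5-bromo-1,3-dimethoxybenzene F5. Copper-catalysed aromatic Finkelstein exchange (NaI, CuI cat., N,N'-dimethylethylenediamine, dioxane, 110 °C) should convert F5 into 3.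

Step 3. The ring may be iodinated at both equivalent ortho positions, or the para-methoxyphenol may undergo oxidative demethylation to the 2,6-dimethoxybenzoquinone. The fallback sets out from 4 and comes back at 5, and replaces the electrophilic iodination by a directed metalation that delivers exactly one iodine. MOM protection (MOMCl, iPr2NEt, CH2Cl2) should give 1,2,3-trimethoxy-5-(methoxymethoxy)benzene F6. Directed ortho-lithiation between the OMOM and OMe groups (n-BuLi, THF, 0 °C) followed by an I2 quench at −78 °C should give 2-iodo-3,4,5-trimethoxy-1-(methoxymethoxy)benzene F7. Acetal cleavage (HCl, MeOH, rt) should give 5.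

**Further compounds**

F1 | step 4 | 4-(benzyloxy)-3,5-dimethoxybenzaldehyde | COc1cc(C=O)cc(OC)c1OCc1ccccc1
F2 | step 4 | 1-(6-hydroxy-2,3,4-trimethoxyphenyl)ethanone | CC(=O)c1c(O)cc(OC)c(OC)c1OC
F3 | step 4 | (E)-3-[4-(benzyloxy)-3,5-dimethoxyphenyl]-1-(6-hydroxy-2,3,4-trimethoxyphenyl)prop-2-en-1-one | COc1cc(/C=C/C(=O)c2c(O)cc(OC)c(OC)c2OC)cc(OC)c1OCc1ccccc1
F4 | step 1 | 4-bromo-2,6-dimethoxyphenol | COc1cc(Br)cc(OC)c1O
F5 | step 1 | 2-(benzyloxy)-5-bromo-1,3-dimethoxybenzene | COc1cc(Br)cc(OC)c1OCc1ccccc1
F6 | step 3 | 1,2,3-trimethoxy-5-(methoxymethoxy)benzene | COCOc1cc(OC)c(OC)c(OC)c1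
F7 | step 3 | 2-iodo-3,4,5-trimethoxy-1-(methoxymethoxy)benzene | COCOc1cc(OC)c(OC)c(OC)c1I
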